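**Retrosynthetic overview**

1. Ring A is the catechol ring bound through oxygen to the para-phenylene ring B; ring C is the catechol ring bound through oxygen to the meta-phenylene ring D. The last operations are O-demethylation, hydrogenation, and closure of the 19-membered ring by McMurry coupling of a ring B / ring C dialdehyde.
2. The ring A–CH2CH2–ring D bridge is cut to a ring A styrene (hydroboration) and the ring D aryl bromide (B-alkyl Suzuki–Miyaura coupling). The ring A–O–ring B ether comes from an SNAr reaction.
3. Feature used: on ring C the carbons C3 (outer OH), C4 (middle OH) and C5 (O–ring D) are contiguous, with the bridge at C1. C4 and C5 are therefore treated as the two carbons of an aryne that has the C3 methoxy group as its neighbour. The C5–O bond and a C4–B bond (later C4–OH) are made together by a three-component coupling of this aryne with 3-bromophenoxide and a pinacol borate.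
4. The ortho-silylaryl triflate that releases the aryne comes from 5-bromovanillin, whose substitution pattern maps onto ring C atom for atom.
5. Ring order: all four benzene rings are bought; the only ring formed is the 19-membered macrocycle, in step 11.

Key step: step 4

Remark: the target has no stereocentre, and the alkene geometry of 24 is left uncontrolled because that double bond is hydrogenated in step 12.

**Route**

Step 1
Reactants: 1 5-bromovanillin
Product: 2 2-bromo-4-(1,3-dioxolan-2-yl)-6-methoxyphenol
Conditions: ethylene glycol, p-TsOH (cat.), toluene, reflux, Dean–Stark; Et3N quench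
Reagents that add atoms: ethylene glycol, OCCO
Why: Acid-catalysed acetalisation with azeotropic removal of water turns the aldehyde into a dioxolane that should withstand n-BuLi in step 3 and alkaline peroxide in step 5, while the phenol stays free.

Step 2
Reactants: 2 2-bromo-4-(1,3-dioxolan-2-yl)-6-methoxyphenol
Product: 3 [2-bromo-4-(1,3-dioxolan-2-yl)-6-methoxyphenoxy]trimethylsilane
Conditions: HMDS, THF, reflux; volatiles removed, used crude
Reagents that add atoms: hexamethyldisilazane, C[Si](C)(C)N[Si](C)(C)C
Why: Silylation of the phenol with hexamethyldisilazane gives the aryl trimethylsilyl ether with ammonia as the only by-product and places silicon on the oxygen next to the C–Br bond for the migration in step 3.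

Step 3
Reactants: 3 [2-bromo-4-(1,3-dioxolan-2-yl)-6-methoxyphenoxy]trimethylsilane
Product: 6 4-(1,3-dioxolan-2-yl)-2-methoxy-6-(trimethylsilyl)phenyl trifluoromethanesulfonate, via aryllithium 4 (not isolated), via lithium silylphenoxide 5 (not isolated)
Conditions: n-BuLi, THF, −78 °C; then Tf2O, −78 → 0 °C
Reagents that add atoms: trifluoromethanesulfonic anhydride, O=S(=O)(OS(=O)(=O)C(F)(F)F)C(F)(F)F
Why: Bromine–lithium exchange gives aryllithium 4, whose carbanion takes the silyl group from the neighbouring oxygen (retro-Brook 1,3 O-to-C silyl migration) to give phenoxide 5, and O-triflation of 5 completes the usual one-pot preparation of an ortho-silylaryl triflate.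

Step 4
Reactants: 6 4-(1,3-dioxolan-2-yl)-2-methoxy-6-(trimethylsilyl)phenyl trifluoromethanesulfonate; 7 3-bromophenol; 8 2-isopropoxy-4,4,5,5-tetramethyl-1,3,2-dioxaborolane
Product: 12 2-[2-(3-bromophenoxy)-4-(1,3-dioxolan-2-yl)-6-methoxyphenyl]-4,4,5,5-tetramethyl-1,3,2-dioxaborolane, via sodium 3-bromophenoxide 9 (not isolated), via methoxyaryne 10 (not isolated), via aryl anion 11 (not isolated)
Conditions: 7, NaH, THF, 0 °C; then 8 (excess), CsF, 18-crown-6, 4 Å MS, 6 added slowly, rt
Reagents that add atoms: none
Why: Proposed new method: CsF desilylates 6, the carbanion so formed expels the neighbouring triflate to give the strained 3-methoxyaryne 10, the proton-free phenoxide 9 adds to the aryne carbon far from OMe (C5–O bond), and the aryl anion 11, flanked by OMe and the new aryloxy group, attacks the boron of 8 with loss of isopropoxide (C4–B bond). The closest known reaction types are the fluoride-triggered O-arylation of phenols by arynes from ortho-silylaryl triflates and three-component aryne couplings in which the aryl anion is intercepted by an added electrophile; interception by an alkoxy pinacol borate after phenoxide addition is the untested part. No ring closes and no stereocentre forms. The step needs oxygen to enter at the aryne carbon remote from OMe and boron at the carbon beside it: the σ-withdrawing methoxy group bends the triple bond so that the remote carbon is the more electrophilic one and the developing charge lies next to oxygen. Capture at boron in preference to protonation should be secured by deprotonating 7 with NaH (hydrogen leaves and no conjugate acid remains), by an ether solvent without acidic C–H bonds, by an excess of 8, and by slow addition of 6 so that neither the aryne nor the triflate, a possible triflyl donor, accumulates. The doubly oxygen-flanked anion is too stabilised to exchange with the aryl bromide of ring D, so the bromine is kept for step 9.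

Step 5
Reactants: 12 2-[2-(3-bromophenoxy)-4-(1,3-dioxolan-2-yl)-6-methoxyphenyl]-4,4,5,5-tetramethyl-1,3,2-dioxaborolane
Product: 13 2-(3-bromophenoxy)-4-(1,3-dioxolan-2-yl)-6-methoxyphenol
Conditions: H2O2 (30% aq), NaOH, THF, 0 °C; neutralised to pH 7–8
Reagents that add atoms: hydrogen peroxide, OO
Why: Hydroperoxide adds to boron and the aryl group migrates from boron to oxygen (oxidation of an arylboronic ester to a phenol), and with the aldehyde masked as the dioxolane no Dakin oxidation can compete.

Step 6
Reactants: 13 2-(3-bromophenoxy)-4-(1,3-dioxolan-2-yl)-6-methoxyphenol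
Product: 14 2-[3-(3-bromophenoxy)-4,5-dimethoxyphenyl]-1,3-dioxolane
Conditions: MeI, K2CO3, DMF, rt
Reagents that add atoms: iodomethane, CI
Why: Williamson O-methylation of the phenoxide with iodomethane, run under basic conditions that also keep the acid-labile para-hydroxy acetal from hydrolysing.

Step 7
Reactants: 15 3-hydroxy-4,5-dimethoxybenzaldehyde; 16 4-fluorobenzonitrile
Product: 17 4-(5-formyl-2,3-dimethoxyphenoxy)benzonitrile
Conditions: K2CO3, DMF, 120 °C
Reagents that add atoms: none
Why: Nucleophilic aromatic substitution in which the phenoxide of 15 displaces the fluoride para to the activating nitrile of 16 through a Meisenheimer intermediate, the aldehyde being inert to K2CO3 in dry DMF.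

Step 8
Reactants: 17 4-(5-formyl-2,3-dimethoxyphenoxy)benzonitrile
Product: 18 4-(5-ethenyl-2,3-dimethoxyphenoxy)benzonitrile
Conditions: Ph3PCH3Br, KOtBu, THF, 0 °C → rt
Reagents that add atoms: methyltriphenylphosphonium bromide, C[P+](c1ccccc1)(c1ccccc1)c1ccccc1.[Br-]
Why: Wittig methylenation of the aldehyde with the non-stabilised ylide at low temperature, where the aryl nitrile reacts far more slowly than the aldehyde.

Step 9
Reactants: 18 4-(5-ethenyl-2,3-dimethoxyphenoxy)benzonitrile; 14 2-[3-(3-bromophenoxy)-4,5-dimethoxyphenyl]-1,3-dioxolane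
Product: 20 4-[5-[2-[3-[5-(1,3-dioxolan-2-yl)-2,3-dimethoxyphenoxy]phenyl]ethyl]-2,3-dimethoxyphenoxy]benzonitrile, via alkyl-9-BBN 19 (not isolated)
Conditions: 18, 9-BBN, THF, 0 °C → rt; then 14, PdCl2(dppf) (cat.), K3PO4 (aq), DMF, 60 °C
Reagents that add atoms: none
Why: Anti-Markovnikov hydroboration of the styrene with 9-BBN, which adds to the alkene much faster than it reduces an aryl nitrile, gives primary alkylborane 19, and B-alkyl Suzuki–Miyaura coupling (oxidative addition of zerovalent palladium into the C–Br bond of 14, base-assisted transmetalation, reductive elimination) forms the ring A–CH2CH2–ring D bridge directly at the saturated level.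

Step 10
Reactants: 20 4-[5-[2-[3-[5-(1,3-dioxolan-2-yl)-2,3-dimethoxyphenoxy]phenyl]ethyl]-2,3-dimethoxyphenoxy]benzonitrile
Product: 23 3-[3-[2-[3-(4-formylphenoxy)-4,5-dimethoxyphenyl]ethyl]phenoxy]-4,5-dimethoxybenzaldehyde, via aluminoimine 21 (not isolated), via aldehyde acetal 22 (not isolated)
Conditions: DIBAL-H, CH2Cl2, −78 → 0 °C; then 2 M HCl, THF, rt
Reagents that add atoms: water, O
Why: DIBAL-H delivers one hydride to the nitrile and stops at the N-aluminoimine 21 at low temperature, and aqueous acid then hydrolyses the imine to aldehyde 22 and the dioxolane to the second aldehyde.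

Step 11
Reactants: 23 3-[3-[2-[3-(4-formylphenoxy)-4,5-dimethoxyphenyl]ethyl]phenoxy]-4,5-dimethoxybenzaldehyde
Product: 24 macrocyclic stilbene tetramethyl ether (19-membered ring; CH=CH between ring B and ring C; E/Z mixture)
Conditions: TiCl4, Zn, pyridine, THF, reflux; 23 added over 12 h at high dilution
Reagents that add atoms: none
Why: Intramolecular McMurry coupling, in which low-valent titanium joins the two aldehydes to a titanium pinacolate and deoxygenates it to the alkene, with slow addition at high dilution favouring closure of the 19-membered ring over chain growth.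

Step 12
Reactants: 24 macrocyclic stilbene tetramethyl ether
Product: 25 tetra-O-methyl ether of the target (saturated macrocycle)
Conditions: H2 (1 atm), Pd/C, EtOAc, rt
Reagents that add atoms: none
Why: Heterogeneous catalytic hydrogenation saturates the stilbene double bond whatever its geometry, while aryl ethers are untouched at atmospheric pressure.

Step 13
Reactants: 25 tetra-O-methyl ether of the target
Product: 26 CNP0511668.0 (target tetraphenol)
Conditions: BBr3, CH2Cl2, −78 °C → rt; then H2O
Reagents that add atoms: none
Why: BBr3 cleavage of the four aryl methyl ethers (boron coordinates oxygen, bromide attacks the methyl group) frees the phenols, and the diaryl ether bonds are inert because bromide cannot attack an aryl carbon.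

**Compound list**

1 | 5-bromovanillin (3-bromo-4-hydroxy-5-methoxybenzaldehyde) | COc1cc(C=O)cc(Br)c1O | starting material
2 | 2-bromo-4-(1,3-dioxolan-2-yl)-6-methoxyphenol | COc1cc(C2OCCO2)cc(Br)c1O | intermediate
3 | [2-bromo-4-(1,3-dioxolan-2-yl)-6-methoxyphenoxy]trimethylsilane | COc1cc(C2OCCO2)cc(Br)c1O[Si](C)(C)C | intermediate
4 | [5-(1,3-dioxolan-2-yl)-3-methoxy-2-(trimethylsilyloxy)phenyl]lithium | COc1cc(C2OCCO2)cc([Li])c1O[Si](C)(C)C | intermediate
5 | lithium 4-(1,3-dioxolan-2-yl)-2-methoxy-6-(trimethylsilyl)phenoxide | COc1cc(C2OCCO2)cc([Si](C)(C)C)c1[O-].[Li+] | intermediate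
6 | 4-(1,3-dioxolan-2-yl)-2-methoxy-6-(trimethylsilyl)phenyl trifluoromethanesulfonate | COc1cc(C2OCCO2)cc([Si](C)(C)C)c1OS(=O)(=O)C(F)(F)F | intermediate
7 | 3-bromophenol | Oc1cccc(Br)c1 | starting material
8 | 2-isopropoxy-4,4,5,5-tetramethyl-1,3,2-dioxaborolane | CC(C)OB1OC(C)(C)C(C)(C)O1 | starting material
9 | sodium 3-bromophenoxide | [Na+].[O-]c1cccc(Br)c1 | intermediate
10 | 5-(1,3-dioxolan-2-yl)-3-methoxybenzyne (triple bond C1–C2, OMe on C3) | COC1=CC(C2OCCO2)=CC#C1 | intermediate
11 | [2-(3-bromophenoxy)-4-(1,3-dioxolan-2-yl)-6-methoxyphenyl]sodium (aryl anion) | COc1cc(C2OCCO2)cc(Oc2cccc(Br)c2)c1[Na] | intermediate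
12 | 2-[2-(3-bromophenoxy)-4-(1,3-dioxolan-2-yl)-6-methoxyphenyl]-4,4,5,5-tetramethyl-1,3,2-dioxaborolane | COc1cc(C2OCCO2)cc(Oc2cccc(Br)c2)c1B1OC(C)(C)C(C)(C)O1 | intermediate
13 | 2-(3-bromophenoxy)-4-(1,3-dioxolan-2-yl)-6-methoxyphenol | COc1cc(C2OCCO2)cc(Oc2cccc(Br)c2)c1O | intermediate
14 | 2-[3-(3-bromophenoxy)-4,5-dimethoxyphenyl]-1,3-dioxolane | COc1cc(C2OCCO2)cc(Oc2cccc(Br)c2)c1OC | intermediate
15 | 3-hydroxy-4,5-dimethoxybenzaldehyde | COc1cc(C=O)cc(O)c1OC | starting material
16 | 4-fluorobenzonitrile | N#Cc1ccc(F)cc1 | starting material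
17 | 4-(5-formyl-2,3-dimethoxyphenoxy)benzonitrile | COc1cc(C=O)cc(Oc2ccc(C#N)cc2)c1OC | intermediate
18 | 4-(5-ethenyl-2,3-dimethoxyphenoxy)benzonitrile | COc1cc(C=C)cc(Oc2ccc(C#N)cc2)c1OC | intermediate
19 | 4-[5-[2-(9-borabicyclo[3.3.1]nonan-9-yl)ethyl]-2,3-dimethoxyphenoxy]benzonitrile | COc1cc(CCB2C3CCCC2CCC3)cc(Oc2ccc(C#N)cc2)c1OC | intermediate
20 | 4-[5-[2-[3-[5-(1,3-dioxolan-2-yl)-2,3-dimethoxyphenoxy]phenyl]ethyl]-2,3-dimethoxyphenoxy]benzonitrile | COc1cc(CCc2cccc(Oc3cc(C4OCCO4)cc(OC)c3OC)c2)cc(Oc2ccc(C#N)cc2)c1OC | intermediate
21 | N-(diisobutylalumino)imine of the ring B aldehyde, dioxolane on ring C intact | COc1cc(CCc2cccc(Oc3cc(C4OCCO4)cc(OC)c3OC)c2)cc(Oc2ccc(C=N[Al](CC(C)C)CC(C)C)cc2)c1OC | intermediate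
22 | 4-[5-[2-[3-[5-(1,3-dioxolan-2-yl)-2,3-dimethoxyphenoxy]phenyl]ethyl]-2,3-dimethoxyphenoxy]benzaldehyde | COc1cc(CCc2cccc(Oc3cc(C4OCCO4)cc(OC)c3OC)c2)cc(Oc2ccc(C=O)cc2)c1OC | intermediate
23 | 3-[3-[2-[3-(4-formylphenoxy)-4,5-dimethoxyphenyl]ethyl]phenoxy]-4,5-dimethoxybenzaldehyde | COc1cc(CCc2cccc(Oc3cc(C=O)cc(OC)c3OC)c2)cc(Oc2ccc(C=O)cc2)c1OC | intermediate
24 | macrocyclic stilbene tetramethyl ether: the target skeleton with four OMe groups and CH=CH between ring B and ring C (E/Z mixture, geometry not fixed) | COc1cc2cc(c1OC)Oc1ccc(cc1)C=Cc1cc(OC)c(OC)c(c1)Oc1cccc(c1)CC2 | intermediate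
25 | tetra-O-methyl ether of the target (both bridges CH2CH2) | COc1cc2cc(c1OC)Oc1ccc(cc1)CCc1cc(OC)c(OC)c(c1)Oc1cccc(c1)CC2 | intermediate
26 | CNP0511668.0 | Oc1cc2cc(c1O)Oc1ccc(cc1)CCc1cc(O)c(O)c(c1)Oc1cccc(c1)CC2 | target

**Step count**

Total: 13 steps. Longest linear sequence: 11 steps (steps 1–6 and 9–13); the ring A / ring B branch is steps 7–8.

**Steps most likely to fail**

1. Step 4 (proposed new method). The aryl anion may be protonated by adventitious proton sources before it reaches boron, which would give the diaryl ether without the C4 substituent. Fluoride and phenoxide may be tied up by the borate as ate complexes, which would slow both aryne release and capture. Released isopropoxide may add to the aryne, and the 2,6-dioxygenated boronate may lose boron on isolation. Fallback with known chemistry, setting out from 15 and returning at 14: Chan–Lam coupling of 15 with 3-bromophenylboronic acid (Cu(OAc)2, pyridine, 4 Å MS, CH2Cl2, air, rt) should give 3-(3-bromophenoxy)-4,5-dimethoxybenzaldehyde F1, in which the aryl bromide is untouched by the copper conditions. Acetalisation of F1 (ethylene glycol, p-TsOH, toluene, Dean–Stark) then gives 14, and steps 1–6 are not needed.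

2. Step 11. Intermolecular carbonyl coupling may outrun ring closure and give oligomers, or the reaction may stop at the pinacol stage. Fallback setting out from 23 and returning at 24: double Wittig methylenation of 23 (Ph3PCH3Br, KOtBu, THF) should give the bis-styrene F2, and ring-closing metathesis of F2 with second-generation Grubbs catalyst in dilute toluene at 80 °C, with removal of ethene, should close the same 19-membered stilbene 24.

3. Step 9. 9-BBN may partly reduce the nitrile, the alkylborane may undergo protodeboronation, or the alkyl–palladium intermediate may undergo β-hydride elimination instead of reductive elimination. Fallback setting out from 18 and 14 and returning at 20: Heck coupling of the styrene 18 with the bromide 14 (Pd(OAc)2, P(o-tol)3, Et3N, DMF, 100 °C) should give the (E)-stilbene F3. Diimide reduction of F3 (TsNHNH2, NaOAc, THF/H2O, reflux) saturates the C=C bond without touching the nitrile or the acetal and gives 20.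

**Further compounds**

F1 | step 4 | 3-(3-bromophenoxy)-4,5-dimethoxybenzaldehyde | COc1cc(C=O)cc(Oc2cccc(Br)c2)c1OC
F2 | step 11 | 1-[2-[3-(4-ethenylphenoxy)-4,5-dimethoxyphenyl]ethyl]-3-(5-ethenyl-2,3-dimethoxyphenoxy)benzene (bis-styrene) | COc1cc(CCc2cccc(Oc3cc(C=C)cc(OC)c3OC)c2)cc(Oc2ccc(C=C)cc2)c1OC
F3 | step 9 | 4-[5-[(E)-2-[3-[5-(1,3-dioxolan-2-yl)-2,3-dimethoxyphenoxy]phenyl]ethenyl]-2,3-dimethoxyphenoxy]benzonitrile | COc1cc(/C=C/c2cccc(Oc3cc(C4OCCO4)cc(OC)c3OC)c2)cc(Oc2ccc(C#N)cc2)c1OC
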